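## Analysis of the target

The target 23 is a cyclohexane with four stereocentres: the quaternary C1 carries a tertiary hydroxyl and the carboxyl group, C3 carries the only free secondary hydroxyl, and C4 and C5 carry the two (E)-4-hydroxycinnamoyl (p-coumaroyl) esters. In the stable chair O1 and O3 are axial and O4 and O5 equatorial, so O1, O3 and O4 lie on one face and O5 on the other (O3/O4 cis, O4/O5 trans), and the descriptors are (1S,3R,4R,5R). The sensitive groups are the two conjugated esters (base-induced acyl migration between O3, O4 and O5, fastest across the cis O3/O4 pair; conjugate addition or E/Z isomerisation), the free phenols, and the tertiary α-hydroxy acid. The difficulty lies less in the skeleton than in regiochemistry: three secondary oxygens of similar reactivity must be told apart, two acylated and one left free, and all four centres must be set as one enantiomer. The strategy rests on C4 and C5 being adjacent, both oxygenated, with C4 next to C3. If C3 is a ketone, C4–C5 is the aldol bond between the α-carbon of an acyloxymethyl ketone (C4) and an aldehyde (C5). O3 is then hidden as a carbonyl while both esters are in place, and the ring closure creates both ester-bearing stereocentres. C1 is insulated by the methylenes C2 and C6 and can come from the chiral pool.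

## Retrosynthetic reasoning

**23 ⇐ 22 ⇐ 21 (protecting groups).** The C1 hydroxyl and carboxyl are tied together in 22 as the dioxolanone derived from 2, and the phenols are silyl ethers in 21. Both are removed last without base, so the esters never meet a phenoxide or alkoxide. Aryl silyl ethers resist the acid that opens the dioxolanone, so the end is two operations: desilylation first, acetal hydrolysis second.

**21 ⇐ 20 (C3 carbinol from the ketone).** The C3–H bond is cut back to the ketone 20. Keeping C3 as a carbonyl until both esters are on removes O3 from every acylation. The forward step has to deliver hydride equatorially so that the hydroxyl ends axial, cis to O4 and O1.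

**20 ⇐ 18 + 13 (O5 ester).** The O5–acyl bond is cut. In 18 the C5 hydroxyl is the only free hydroxyl, so acylation with 13 (through its chloride 19) needs no selectivity. Because both esters are the same acyl group, an O4→O5 shift in 18 would be harmless.

**18 ⇐ 15 (C4–C5, ring closure).** This is the central disconnection. Cutting C4–C5 opens the ring to the keto-aldehyde 15, in which the O4 coumarate is already attached as an acyloxymethyl ketone. The bond is cut here because it is the only ring bond flanked by a carbonyl-level carbon (C3) on one side and a carbinol (C5) on the other, and because it creates both esterified centres at once. The forward reaction is an enamine aldol with the amino acid 16 through enamine 17. It must enolise the ketone toward C4, close the six-membered ring, and set C4 and C5 trans to each other with O4 cis to O1. The open-chain "anti" rule for oxygenated donors cannot simply be carried over: the tether decides which aldehyde face is presented, and the trans ring relationship comes from the (E)-enamine and a chair-like closure (see step 10).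

**15 ⇐ 14 (aldehyde unmasking).** The C5 aldehyde is carried as the dimethyl acetal 14 so that 15 is formed in one mild acidic step immediately before the ring closure and is never exposed to base.

**14 ⇐ 10 + 13 (C4–O4 ester).** The ester C–O bond at C4 is cut to the bromomethyl ketone 10 and the carboxylic acid 13 (from 11 via 12). A carboxylate displacement makes the acyloxymethyl ketone directly. A route through a diol would need a selective acylation and an oxidation, and would leave a free hydroxyl within reach of the lactone-type carbonyl.

**10 ⇐ 9 (C3 carbonyl).** The ketone is traced back to the 1,1-disubstituted alkene of 9 (ozonolysis). The alkene is cleaved before any cinnamate is present, so no alkene selectivity is needed.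

**9 ⇐ 6 + 7 (C1–C2, quaternary centre).** The C1–C2 bond is cut to the enolate 8 of dioxolanone 6 and the allylic dibromide 7. The acetal carbon of 6 remembers the configuration while C1 is planar, and the electrophile enters opposite the tert-butyl group, so C1 is formed with retention.

**6 ⇐ 5 ⇐ 4 ⇐ 3 ⇐ 1 + 2 (C6–C5 arm and chiral pool).** The C6–C5 arm is the CH2CO2H arm of 1, taken from acid to alcohol to aldehyde to acetal. The dioxolanone comes from 1 and 2. All carbons of the ring except C2–C4 thus come from 1, and C2–C4 come from 7.

## Alternatives that were turned down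

**Alternative 1:** The disconnection is the C1–C2 bond, back to the open-chain seven-carbon keto acid phosphate A1 (3-deoxy-D-arabino-hept-2-ulosonic acid 7-phosphate). In the forward key step the synthase that makes A2, with its nicotinamide cofactor and divalent cobalt, converts A1 into 3-dehydroquinic acid A2. The sequence is oxidation, loss of phosphate, re-reduction and an intramolecular aldol addition, which closes the carbocycle.
- For it: one aqueous step gives the ring with C1, C4 and C5 in the natural configuration and C3 already a ketone, so it shares the idea of hiding O3 as a carbonyl. Its stereocontrol in ring formation is stronger than any small-molecule catalyst can promise.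
- Against it: A1 is not a shelf chemical and must itself be made enzymatically or in many steps. A2 is a very polar, unprotected hydroxy keto acid that readily loses its C1 hydroxyl by β-elimination, because the C3 ketone acidifies C2. Its carboxyl would have to be protected before a twofold acylation at O4/O5, so the endgame is no shorter than 18 → 23.
- Comparison: the chosen route works entirely with protected, organic-soluble intermediates from 1, has C1 already masked as a dioxolanone, and has one ester in place before the ring exists.

**Alternative 2:** The disconnection is the C5–C6 bond, with C1 as a ring ketone. The methyl keto-aldehyde A4, derived from the deoxypentose A3, is enolised at C6 by an amine or mild base and adds to the C5 aldehyde to give the β-hydroxy cyclohexanone A5.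
- For it: it is short and uses the chiral pool. The O3/O4 cis pair is in place as an acetonide, and the donor is a plain methyl ketone with no α-heteroatom and no ester on board, so this aldol is simpler and more robust than step 10.
- Against it: C1 is still a ketone, so the quaternary carbinol with its carboxyl must be added later (cyanohydrin-type one-carbon addition) with facial control on a flexible ring. The acetonide pairs O3 with O4, whereas the target needs O4 and O5 esterified and O3 free, so the protection has to be reshuffled and a cis-diol differentiated. A5 is prone to β-elimination of water. Working through the descriptors, ring C4 of A5 is C4 of the pentose and must be (S) there, so the sugar needed is A3, the L-series (3R,4S) enantiomer, which is the scarce one of the pair.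
- Comparison: the chosen route builds C1 first with carboxyl and tertiary oxygen in place and separates O3 from O4/O5 by oxidation state instead of by protecting groups.

**Alternative 3:** The disconnection is the C3–C4 bond. SmI2 (samarium diiodide, divalent samarium) reduces the 1,6-dialdehyde A6 and couples the two carbonyl carbons to the cis-diol A7.
- For it: the ring and both carbinol centres C3 and C4 form in one step, chelated samarium pinacol cyclisations normally give cis-diols, and O1, O5 and the carboxyl are already differentiated. It sets C3 in the ring-forming step, which the chosen route does only by a separate reduction.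
- Against it: the product has O3 and O4 free as a cis-diol, which is exactly the pair that must be told apart, with acyl migration between them fast. O5 needs deprotection and a separate esterification. A6 must already hold C1 and C5 on an open chain (the α-alkoxy aldehyde at C5 can epimerise). The face of the new diol relative to C1/C5 rests on substrate control alone.
- Comparison: the chosen route never has O3 and O4 free together and carries one coumarate through the ring closure.

Key step: step 10

Assumption: ring atoms keep the locants of 23 throughout (C1 quaternary carbinol carbon, C3 free hydroxyl, C4 and C5 ester carbons), also in open-chain precursors; 7 and 16 are taken as commercial.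

## Route

Step 1
Reactants: 1 (S)-malic acid; 2 pivalaldehyde
Product: 3 2-[(2S,4S)-2-tert-butyl-5-oxo-1,3-dioxolan-4-yl]acetic acid
Conditions: TsOH (cat.), H2SO4 (cat.), pentane, reflux, azeotropic removal of water; recrystallisation
Reagents that add atoms: none
Why: Acid-catalysed acetalisation of the α-hydroxy acid unit gives the five-membered dioxolanone; under equilibrating conditions the cis isomer (tert-butyl and CH2CO2H on the same face) predominates and is purified by crystallisation, so the new acetal centre (S) is set by the carbinol centre of 1 (first stage of the self-regeneration of stereocentres).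

Step 2
Reactants: 3 2-[(2S,4S)-2-tert-butyl-5-oxo-1,3-dioxolan-4-yl]acetic acid
Product: 4 (2S,5S)-2-tert-butyl-5-(2-hydroxyethyl)-1,3-dioxolan-4-one
Conditions: BH3·SMe2, THF, 0 °C → rt; aqueous work-up at 0 °C
Reagents that add atoms: none
Why: Borane reduces a free carboxylic acid through its acyloxyborane much faster than it attacks the lactone-type dioxolanone carbonyl, so the side chain is taken chemoselectively to the primary alcohol; 4 is kept cold and neutral and used at once because it can translactonise to a γ-butyrolactone.

Step 3
Reactants: 4 (2S,5S)-2-tert-butyl-5-(2-hydroxyethyl)-1,3-dioxolan-4-one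
Product: 5 2-[(2S,4S)-2-tert-butyl-5-oxo-1,3-dioxolan-4-yl]acetaldehyde
Conditions: DMP (1,1,1-triacetoxy-1,1-dihydro-1,2-benziodoxol-3(1H)-one), CH2Cl2, 0 °C → rt
Reagents that add atoms: none
Why: Dess–Martin oxidation of the primary alcohol stops at the aldehyde and runs without base, which would eliminate the β-acetal oxygen of 5.

Step 4
Reactants: 5 2-[(2S,4S)-2-tert-butyl-5-oxo-1,3-dioxolan-4-yl]acetaldehyde
Product: 6 (2S,5S)-2-tert-butyl-5-(2,2-dimethoxyethyl)-1,3-dioxolan-4-one
Conditions: HC(OMe)3, CSA (cat.), CH2Cl2, rt; Et3N quench
Reagents that add atoms: trimethyl orthoformate, COC(OC)OC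
Why: Acid-catalysed acetalisation with the orthoester as methoxy source and water scavenger masks the aldehyde for the enolate, ozonolysis and carboxylate steps; a dimethyl acetal is chosen because it hydrolyses far faster than the acylal-type dioxolanone.

Step 5
Reactants: 6 (2S,5S)-2-tert-butyl-5-(2,2-dimethoxyethyl)-1,3-dioxolan-4-one; 7 3-bromo-2-(bromomethyl)prop-1-ene
Product: 9 (2S,5S)-5-[2-(bromomethyl)prop-2-en-1-yl]-2-tert-butyl-5-(2,2-dimethoxyethyl)-1,3-dioxolan-4-one, via lithium enolate 8 (not isolated)
Conditions: LiN(SiMe3)2, THF, −78 °C; then cannulated into 7 (3 equiv), THF, −78 → −40 °C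
Reagents that add atoms: none
Why: Deprotonation gives the planar enolate 8, whose only stereocentre is the acetal carbon; the allylic bromide is attacked on the face opposite the tert-butyl group (enolate alkylation, self-regeneration of stereocentres), so the quaternary centre (later C1) forms with the new arm trans to tert-butyl, that is with overall retention; adding 8 to excess 7 suppresses twofold alkylation of the symmetrical dibromide.

Step 6
Reactants: 9 (2S,5S)-5-[2-(bromomethyl)prop-2-en-1-yl]-2-tert-butyl-5-(2,2-dimethoxyethyl)-1,3-dioxolan-4-one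
Product: 10 (2S,5R)-5-(3-bromo-2-oxopropyl)-2-tert-butyl-5-(2,2-dimethoxyethyl)-1,3-dioxolan-4-one
Conditions: O3, CH2Cl2, −78 °C, to first blue colour; then Me2S (1.5 equiv), −78 → 0 °C; concentrated cold
Reagents that add atoms: ozone, [O-][O+]=O
Why: Ozonolysis with reductive work-up cleaves the only C=C bond of 9 and turns the allylic bromide into a bromomethyl ketone without acid or base, so acetal and dioxolanone are untouched; the sulfide is kept to a slight excess and removed cold because it could slowly S-alkylate the bromomethyl ketone. The descriptor of the quaternary centre changes from S to R only because the priorities of its two arms change.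

Step 7
Reactants: 11 p-coumaric acid
Product: 13 (2E)-3-{4-[(tert-butyldimethylsilyl)oxy]phenyl}prop-2-enoic acid, via bis-silylated coumarate 12 (not isolated)
Conditions: TBSCl (2.5 equiv), imidazole, DMF, rt; then AcOH/THF/H2O, rt
Reagents that add atoms: tert-butyldimethylsilyl chloride, CC(C)(C)[Si](C)(C)Cl
Why: Silylation of both acidic groups followed by selective hydrolysis of the much more labile silyl ester leaves the phenol as an aryl silyl ether; an ether is preferred to a phenolic ester, which would acylate the amine catalyst in step 10.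

Step 8
Reactants: 10 (2S,5R)-5-(3-bromo-2-oxopropyl)-2-tert-butyl-5-(2,2-dimethoxyethyl)-1,3-dioxolan-4-one; 13 (2E)-3-{4-[(tert-butyldimethylsilyl)oxy]phenyl}prop-2-enoic acid
Product: 14 3-[(2S,4R)-2-tert-butyl-4-(2,2-dimethoxyethyl)-5-oxo-1,3-dioxolan-4-yl]-2-oxopropyl (2E)-3-{4-[(tert-butyldimethylsilyl)oxy]phenyl}prop-2-enoate
Conditions: KHCO3, DMF, 0 °C → rt
Reagents that add atoms: none
Why: SN2 displacement of an α-bromo ketone by a carboxylate is fast under bicarbonate conditions and forms the C4–O4 ester bond without any hydroxyl intermediate, so neither acyl migration nor lactonisation onto the dioxolanone can occur.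

Step 9
Reactants: 14 3-[(2S,4R)-2-tert-butyl-4-(2,2-dimethoxyethyl)-5-oxo-1,3-dioxolan-4-yl]-2-oxopropyl (2E)-3-{4-[(tert-butyldimethylsilyl)oxy]phenyl}prop-2-enoate
Product: 15 3-[(2S,4R)-2-tert-butyl-5-oxo-4-(2-oxoethyl)-1,3-dioxolan-4-yl]-2-oxopropyl (2E)-3-{4-[(tert-butyldimethylsilyl)oxy]phenyl}prop-2-enoate
Conditions: TFA/H2O (1:1), CHCl3, 0 °C
Reagents that add atoms: water, O
Why: Brief aqueous acid hydrolyses the dimethyl acetal, while the dioxolanone (an acylal whose oxocarbenium ion is destabilised by the acyl group), the aryl silyl ether and the esters are stable under these conditions; 15 is used directly.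

Step 10
Reactants: 15 3-[(2S,4R)-2-tert-butyl-5-oxo-4-(2-oxoethyl)-1,3-dioxolan-4-yl]-2-oxopropyl (2E)-3-{4-[(tert-butyldimethylsilyl)oxy]phenyl}prop-2-enoate; 16 L-proline (catalyst)
Product: 18 (2S,5R,7R,8S)-2-tert-butyl-7-hydroxy-4,9-dioxo-1,3-dioxaspiro[4.5]decan-8-yl (2E)-3-{4-[(tert-butyldimethylsilyl)oxy]phenyl}prop-2-enoate, via proline enamine 17 (not isolated)
Conditions: 16 (30 mol%), DMSO (0.05 M), rt
Reagents that add atoms: none
Why: Condensation of the C3 ketone of 15 with 16 (loss of water) gives an iminium ion that tautomerises toward the more acidic, oxygen-bearing C4 to the (E)-enamine 17 (O4 trans to nitrogen); its C4 adds to the C5 aldehyde, which is activated by a hydrogen bond from the carboxylic acid of the catalyst, and the water set free in the condensation hydrolyses the new iminium ion to 18 and returns 16 unchanged for the next turnover. The closest known reaction type is the proline-catalysed intramolecular enamine aldol of the Hajos–Parrish type, combined with the known preference of α-oxygenated ketones to react through the oxygen-substituted enamine. The ring closes in the 6-(enolendo)-exo-trig mode through a chair-like transition state; the regioisomeric C2 enamine could only give a four-membered ring and reverts. C4 is controlled by the (E)-geometry of the enamine together with the enamine face that carries the carboxylic acid of the (S)-catalyst, the same sense that this catalyst shows with hydroxyacetone-type donors, which places O4 pseudo-axial and cis to O1. C5 is controlled by the tether: with the aldehyde oxygen held by the carboxylic acid, C6 can only lie on the C2 side, which places O5 pseudo-axial and trans to O4, and ring inversion then gives the 4,5-trans-diequatorial product in which the spiro carbon is C1, the ketone C3, the ester carbon C4 and the carbinol C5. Because C4 stays epimerisable next to the ketone, any cis isomer can drain into the more stable trans-diequatorial one. The step needs the ketone and not the aldehyde to act as donor, which is secured by the absence of a ring-forming path for the aldehyde enamine, the neopentyl position of C6 and high dilution; it also needs the absolute sense at C4/C5 to be set by the catalyst and not by C1, which is the point to be tested.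

Step 11
Reactants: 18 (2S,5R,7R,8S)-2-tert-butyl-7-hydroxy-4,9-dioxo-1,3-dioxaspiro[4.5]decan-8-yl (2E)-3-{4-[(tert-butyldimethylsilyl)oxy]phenyl}prop-2-enoate; 13 (2E)-3-{4-[(tert-butyldimethylsilyl)oxy]phenyl}prop-2-enoic acid
Product: 20 (2S,5R,7R,8S)-2-tert-butyl-4,9-dioxo-1,3-dioxaspiro[4.5]decane-7,8-diyl bis[(2E)-3-{4-[(tert-butyldimethylsilyl)oxy]phenyl}prop-2-enoate], via acid chloride 19 (not isolated)
Conditions: 13, Me2C=C(Cl)NMe2, CH2Cl2, 0 °C → rt; then 18, pyridine, CH2Cl2, 0 °C → rt
Reagents that add atoms: none
Why: The acid chloride 19 is generated under neutral conditions with the α-chloroenamine and acylates the secondary C5 hydroxyl through an acylpyridinium ion with pyridine as the only base; C3 is still a ketone, so no second hydroxyl competes, and the weak base together with the equatorial, poorly aligned C5–O bond disfavours E1cB loss of the new ester.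

Step 12
Reactants: 20 (2S,5R,7R,8S)-2-tert-butyl-4,9-dioxo-1,3-dioxaspiro[4.5]decane-7,8-diyl bis[(2E)-3-{4-[(tert-butyldimethylsilyl)oxy]phenyl}prop-2-enoate]
Product: 21 (2S,5S,7R,8R,9R)-2-tert-butyl-9-hydroxy-4-oxo-1,3-dioxaspiro[4.5]decane-7,8-diyl bis[(2E)-3-{4-[(tert-butyldimethylsilyl)oxy]phenyl}prop-2-enoate]
Conditions: Li[HB(sBu)3] (1.1 equiv), THF, −78 °C; AcOH, −78 °C
Reagents that add atoms: none
Why: The bulky trialkylborohydride attacks the C3 carbonyl from the equatorial direction because the axial trajectory is blocked by the syn-axial C1–O bond and H5, which gives the axial alcohol cis to O4 and O1 (substrate-controlled hydride reduction); ketone reduction at −78 °C is much faster than conjugate reduction of the cinnamate esters, and the acetic acid quench at −78 °C protonates the alkoxide before it can attack the neighbouring O4 ester.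

Step 13
Reactants: 21 (2S,5S,7R,8R,9R)-2-tert-butyl-9-hydroxy-4-oxo-1,3-dioxaspiro[4.5]decane-7,8-diyl bis[(2E)-3-{4-[(tert-butyldimethylsilyl)oxy]phenyl}prop-2-enoate]
Product: 22 (2S,5S,7R,8R,9R)-2-tert-butyl-9-hydroxy-4-oxo-1,3-dioxaspiro[4.5]decane-7,8-diyl bis[(2E)-3-(4-hydroxyphenyl)prop-2-enoate]
Conditions: HF·pyridine, pyridine/THF, 0 °C → rt
Reagents that add atoms: none
Why: Fluoride cleaves the aryl silyl ethers through formation of the strong Si–F bond under buffered, mildly acidic conditions, so no phenoxide or alkoxide is formed and acyl migration is avoided; esters and dioxolanone are inert to this reagent.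

Step 14
Reactants: 22 (2S,5S,7R,8R,9R)-2-tert-butyl-9-hydroxy-4-oxo-1,3-dioxaspiro[4.5]decane-7,8-diyl bis[(2E)-3-(4-hydroxyphenyl)prop-2-enoate]
Product: 23 (1S,3R,4R,5R)-1,3-dihydroxy-4,5-bis{[(2E)-3-(4-hydroxyphenyl)prop-2-enoyl]oxy}cyclohexane-1-carboxylic acid
Conditions: 2 M aq. HCl/THF (1:3), rt
Reagents that add atoms: water, O
Why: Acid-catalysed hydrolysis of the acylal opens the dioxolanone and liberates the tertiary hydroxyl and the carboxylic acid together with pivalaldehyde; secondary cinnamate esters survive dilute aqueous acid at room temperature, and acyl migration is slow under acidic conditions.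

## Compound list

1 | (S)-malic acid | OC(=O)C[C@@H](C(=O)O)O | starting material
2 | pivalaldehyde (2,2-dimethylpropanal) | CC(C)(C)C=O | starting material
3 | 2-[(2S,4S)-2-tert-butyl-5-oxo-1,3-dioxolan-4-yl]acetic acid (tert-butyl cis to the acetic acid arm) | OC(=O)C[C@@H]1O[C@H](C(C)(C)C)OC1=O | intermediate
4 | (2S,5S)-2-tert-butyl-5-(2-hydroxyethyl)-1,3-dioxolan-4-one | OCC[C@@H]1O[C@H](C(C)(C)C)OC1=O | intermediate
5 | 2-[(2S,4S)-2-tert-butyl-5-oxo-1,3-dioxolan-4-yl]acetaldehyde | O=CC[C@@H]1O[C@H](C(C)(C)C)OC1=O | intermediate
6 | (2S,5S)-2-tert-butyl-5-(2,2-dimethoxyethyl)-1,3-dioxolan-4-one | COC(OC)C[C@@H]1O[C@H](C(C)(C)C)OC1=O | intermediate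
7 | 3-bromo-2-(bromomethyl)prop-1-ene | C=C(CBr)CBr | starting material
8 | lithium (2S)-2-tert-butyl-5-(2,2-dimethoxyethyl)-1,3-dioxol-4-olate | COC(OC)CC1=C(O[Li])O[C@@H](C(C)(C)C)O1 | intermediate
9 | (2S,5S)-5-[2-(bromomethyl)prop-2-en-1-yl]-2-tert-butyl-5-(2,2-dimethoxyethyl)-1,3-dioxolan-4-one (tert-butyl cis to the acetal arm) | COC(OC)C[C@]1(CC(=C)CBr)O[C@H](C(C)(C)C)OC1=O | intermediate
10 | (2S,5R)-5-(3-bromo-2-oxopropyl)-2-tert-butyl-5-(2,2-dimethoxyethyl)-1,3-dioxolan-4-one | COC(OC)C[C@]1(CC(=O)CBr)O[C@H](C(C)(C)C)OC1=O | intermediate
11 | p-coumaric acid, (2E)-3-(4-hydroxyphenyl)prop-2-enoic acid | OC(=O)/C=C/c1ccc(O)cc1 | starting material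
12 | tert-butyldimethylsilyl (2E)-3-{4-[(tert-butyldimethylsilyl)oxy]phenyl}prop-2-enoate | CC(C)(C)[Si](C)(C)OC(=O)/C=C/c1ccc(O[Si](C)(C)C(C)(C)C)cc1 | intermediate
13 | (2E)-3-{4-[(tert-butyldimethylsilyl)oxy]phenyl}prop-2-enoic acid | OC(=O)/C=C/c1ccc(O[Si](C)(C)C(C)(C)C)cc1 | intermediate
14 | 3-[(2S,4R)-2-tert-butyl-4-(2,2-dimethoxyethyl)-5-oxo-1,3-dioxolan-4-yl]-2-oxopropyl (2E)-3-{4-[(tert-butyldimethylsilyl)oxy]phenyl}prop-2-enoate | COC(OC)C[C@]1(CC(=O)COC(=O)/C=C/c2ccc(O[Si](C)(C)C(C)(C)C)cc2)O[C@H](C(C)(C)C)OC1=O | intermediate
15 | 3-[(2S,4R)-2-tert-butyl-5-oxo-4-(2-oxoethyl)-1,3-dioxolan-4-yl]-2-oxopropyl (2E)-3-{4-[(tert-butyldimethylsilyl)oxy]phenyl}prop-2-enoate (4,5-seco keto-aldehyde) | O=CC[C@]1(CC(=O)COC(=O)/C=C/c2ccc(O[Si](C)(C)C(C)(C)C)cc2)O[C@H](C(C)(C)C)OC1=O | intermediate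
16 | L-proline, (S)-pyrrolidine-2-carboxylic acid (catalyst) | OC(=O)[C@@H]1CCCN1 | starting material
17 | (E)-enamine of 15 with 16 (pyrrolidine nitrogen on C3, C3=C4 double bond, O4 trans to nitrogen) | O=CC[C@]1(C/C(N2CCC[C@H]2C(=O)O)=C\OC(=O)/C=C/c2ccc(O[Si](C)(C)C(C)(C)C)cc2)O[C@H](C(C)(C)C)OC1=O | intermediate
18 | (2S,5R,7R,8S)-2-tert-butyl-7-hydroxy-4,9-dioxo-1,3-dioxaspiro[4.5]decan-8-yl (2E)-3-{4-[(tert-butyldimethylsilyl)oxy]phenyl}prop-2-enoate (O4 ester and O5 hydroxyl trans, O4 cis to ring O1) | O=C(/C=C/c1ccc(O[Si](C)(C)C(C)(C)C)cc1)O[C@@H]1C(=O)C[C@@]2(C[C@H]1O)O[C@H](C(C)(C)C)OC2=O | intermediate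
19 | (2E)-3-{4-[(tert-butyldimethylsilyl)oxy]phenyl}prop-2-enoyl chloride | ClC(=O)/C=C/c1ccc(O[Si](C)(C)C(C)(C)C)cc1 | intermediate
20 | (2S,5R,7R,8S)-2-tert-butyl-4,9-dioxo-1,3-dioxaspiro[4.5]decane-7,8-diyl bis[(2E)-3-{4-[(tert-butyldimethylsilyl)oxy]phenyl}prop-2-enoate] | O=C(/C=C/c3ccc(O[Si](C)(C)C(C)(C)C)cc3)O[C@@H]1C(=O)C[C@@]2(C[C@H]1OC(=O)/C=C/c4ccc(O[Si](C)(C)C(C)(C)C)cc4)O[C@H](C(C)(C)C)OC2=O | intermediate
21 | (2S,5S,7R,8R,9R)-2-tert-butyl-9-hydroxy-4-oxo-1,3-dioxaspiro[4.5]decane-7,8-diyl bis[(2E)-3-{4-[(tert-butyldimethylsilyl)oxy]phenyl}prop-2-enoate] (C3 hydroxyl axial, cis to O4 and O1) | O=C(/C=C/c3ccc(O[Si](C)(C)C(C)(C)C)cc3)O[C@@H]1[C@H](O)C[C@@]2(C[C@H]1OC(=O)/C=C/c4ccc(O[Si](C)(C)C(C)(C)C)cc4)O[C@H](C(C)(C)C)OC2=O | intermediate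
22 | (2S,5S,7R,8R,9R)-2-tert-butyl-9-hydroxy-4-oxo-1,3-dioxaspiro[4.5]decane-7,8-diyl bis[(2E)-3-(4-hydroxyphenyl)prop-2-enoate] | O=C(/C=C/c3ccc(O)cc3)O[C@@H]1[C@H](O)C[C@@]2(C[C@H]1OC(=O)/C=C/c4ccc(O)cc4)O[C@H](C(C)(C)C)OC2=O | intermediate
23 | (1S,3R,4R,5R)-1,3-dihydroxy-4,5-bis{[(2E)-3-(4-hydroxyphenyl)prop-2-enoyl]oxy}cyclohexane-1-carboxylic acid | O=C(/C=C/c1ccc(O)cc1)O[C@@H]1[C@H](O)C[C@@](O)(C(=O)O)C[C@H]1OC(=O)/C=C/c1ccc(O)cc1 | target

## Step count and least certain steps

Total step count: 14. Longest linear sequence: 13 steps (steps 1–6 and 8–14 from 1); step 7 is the side branch from 11.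

**Step 10 (key step).** Several processes can compete:
- condensation of the catalyst with the aldehyde instead of the ketone, leading to intermolecular self-aldolisation;
- loss of the β-oxygen O1 through the C2 enamine (opening of the dioxolanone), or dehydration across C4–C5;
- erosion of facial control if catalyst control and the bias of the C1 centre oppose each other, giving the 4,5-bis-epimer;
- transfer of the activated O4 acyl group to the catalyst nitrogen.

Fallback: O4 is carried through the ring closure as a free hydroxyl (a hydroxyacetone-type donor) and both coumarates are attached afterwards. It sets out from 10. Displacement of bromide with HCO2Na in DMF gives 3-[(2S,4R)-2-tert-butyl-4-(2,2-dimethoxyethyl)-5-oxo-1,3-dioxolan-4-yl]-2-oxopropyl formate F1. Brief methanolysis (KHCO3, MeOH, 0 °C) gives the hydroxymethyl ketone (2S,5R)-2-tert-butyl-5-(2,2-dimethoxyethyl)-5-(3-hydroxy-2-oxopropyl)-1,3-dioxolan-4-one F2. Acetal hydrolysis as in step 9 gives 2-[(2S,4R)-2-tert-butyl-4-(3-hydroxy-2-oxopropyl)-5-oxo-1,3-dioxolan-4-yl]acetaldehyde F3. Catalyst 16 in DMSO should close it to (2S,5R,8S,9R)-2-tert-butyl-8,9-dihydroxy-1,3-dioxaspiro[4.5]decane-4,7-dione F4. Twofold acylation of F4 with 19 (2.5 equiv) and pyridine, while C3 is still a ketone, comes back to the route at 20.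

**Step 5.** One molecule of 7 can bridge two enolates (twofold alkylation), and the enolate can decompose if it warms before it is alkylated.

Fallback: from 6 (through 8), alkylation with the monofunctional 2,3-dibromopropene gives (2S,5R)-5-(2-bromoprop-2-en-1-yl)-2-tert-butyl-5-(2,2-dimethoxyethyl)-1,3-dioxolan-4-one F5. NBS in NaOAc-buffered aqueous MeCN then converts the 2-bromoallyl group into the bromomethyl ketone and comes back at 10.

**Step 11.** E1cB elimination of the new β-acyloxy group (or of O1) from the ketone can occur under the acylation conditions, or the acylation of the hydroxyl next to the O4 ester can be sluggish.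

Fallback: reduction and acylation change places. From 18, hydroxyl-directed reduction with Me4NBH(OAc)3 in MeCN/AcOH (Evans–Saksena reduction, hydride delivered from the O5-bound borate to give the 1,3-anti diol, that is the axial C3 hydroxyl) gives (2S,7R,9R)-2-tert-butyl-7,9-dihydroxy-4-oxo-1,3-dioxaspiro[4.5]decan-8-yl (2E)-3-{4-[(tert-butyldimethylsilyl)oxy]phenyl}prop-2-enoate F6. Selective acylation of its equatorial O5 hydroxyl over the axial, more hindered O3 hydroxyl with 19 (1.1 equiv) and pyridine at −20 °C comes back at 21.

**Step 12.** Facial selectivity may be insufficient (formation of the equatorial C3 epimer), a cinnamate may undergo conjugate reduction, or the O4 acyl group may migrate to the new cis alkoxide before the quench.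

Fallback: from 20, a catalyst-controlled Corey–Bakshi–Shibata reduction ((S)-configured B-methyl oxazaborolidine, catecholborane, toluene, −78 °C) reduces the boron-bound ketone without a free alkoxide. The facial sense is set by the catalyst with C4 as the large flank. It gives 21 directly and forms no compound outside the main list (entry F0).

**Step 14.** Hydrolysis of the acylal may be slow, so that long exposure to acid causes partial ester hydrolysis or O4→O3 migration.

Fallback: from 22, acid-catalysed alcoholysis of the dioxolanone with allyl alcohol (HCl from AcCl, rt) gives prop-2-en-1-yl (1S,3R,4R,5R)-1,3-dihydroxy-4,5-bis{[(2E)-3-(4-hydroxyphenyl)prop-2-enoyl]oxy}cyclohexane-1-carboxylate F7. Pd(PPh3)4 (zerovalent palladium) and morpholine in THF then cleave the allyl ester under neutral conditions and come back at 23.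

## Further compounds

F1 | step 10 | 3-[(2S,4R)-2-tert-butyl-4-(2,2-dimethoxyethyl)-5-oxo-1,3-dioxolan-4-yl]-2-oxopropyl formate | COC(OC)C[C@]1(CC(=O)COC=O)O[C@H](C(C)(C)C)OC1=O
F2 | step 10 | (2S,5R)-2-tert-butyl-5-(2,2-dimethoxyethyl)-5-(3-hydroxy-2-oxopropyl)-1,3-dioxolan-4-one | COC(OC)C[C@]1(CC(=O)CO)O[C@H](C(C)(C)C)OC1=O
F3 | step 10 | 2-[(2S,4R)-2-tert-butyl-4-(3-hydroxy-2-oxopropyl)-5-oxo-1,3-dioxolan-4-yl]acetaldehyde | O=CC[C@]1(CC(=O)CO)O[C@H](C(C)(C)C)OC1=O
F4 | step 10 | (2S,5R,8S,9R)-2-tert-butyl-8,9-dihydroxy-1,3-dioxaspiro[4.5]decane-4,7-dione | O[C@@H]1C(=O)C[C@@]2(C[C@H]1O)O[C@H](C(C)(C)C)OC2=O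
F5 | step 5 | (2S,5R)-5-(2-bromoprop-2-en-1-yl)-2-tert-butyl-5-(2,2-dimethoxyethyl)-1,3-dioxolan-4-one | COC(OC)C[C@]1(CC(Br)=C)O[C@H](C(C)(C)C)OC1=O
F6 | step 11 | (2S,7R,9R)-2-tert-butyl-7,9-dihydroxy-4-oxo-1,3-dioxaspiro[4.5]decan-8-yl (2E)-3-{4-[(tert-butyldimethylsilyl)oxy]phenyl}prop-2-enoate (ester oxygen cis to the C3 hydroxyl and ring O1, trans to the C5 hydroxyl) | O=C(/C=C/c3ccc(O[Si](C)(C)C(C)(C)C)cc3)O[C@@H]1[C@H](O)C[C@@]2(C[C@H]1O)O[C@H](C(C)(C)C)OC2=O
F0 | step 12 | none | none
F7 | step 14 | prop-2-en-1-yl (1S,3R,4R,5R)-1,3-dihydroxy-4,5-bis{[(2E)-3-(4-hydroxyphenyl)prop-2-enoyl]oxy}cyclohexane-1-carboxylate | O=C(/C=C/c1ccc(O)cc1)O[C@@H]1[C@H](O)C[C@@](O)(C(=O)OCC=C)C[C@H]1OC(=O)/C=C/c1ccc(O)cc1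
A1 | alternative 1 | 3-deoxy-D-arabino-hept-2-ulosonic acid 7-phosphate, (4R,5S,6R)-4,5,6-trihydroxy-2-oxo-7-(phosphonooxy)heptanoic acid | OC(=O)C(=O)C[C@@H](O)[C@H](O)[C@H](O)COP(=O)(O)O
A2 | alternative 1 | 3-dehydroquinic acid, (1R,3R,4S)-1,3,4-trihydroxy-5-oxocyclohexane-1-carboxylic acid | O[C@@H]1C(=O)C[C@@](O)(C(=O)O)C[C@H]1O
A3 | alternative 2 | 2-deoxy-L-ribose, (3R,4S)-3,4,5-trihydroxypentanal | O=CC[C@@H](O)[C@@H](O)CO
A4 | alternative 2 | (4R,5R)-2,2-dimethyl-5-(2-oxopropyl)-1,3-dioxolane-4-carbaldehyde | CC(=O)C[C@H]1OC(C)(C)O[C@H]1C=O
A5 | alternative 2 | (3R,4S,5R)-5-hydroxy-3,4-(isopropylidenedioxy)cyclohexan-1-one | O=C1C[C@H]2OC(C)(C)O[C@H]2[C@H](O)C1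
A6 | alternative 3 | tert-butyl (2R,4R)-4-[(4-methoxybenzyl)oxy]-5-oxo-2-(2-oxoethyl)-2-[(triethylsilyl)oxy]pentanoate | O=CC[C@@](O[Si](CC)(CC)CC)(C(=O)OC(C)(C)C)C[C@H](C=O)OCc1ccc(OC)cc1
A7 | alternative 3 | tert-butyl 5-O-(4-methoxybenzyl)-1-O-(triethylsilyl)quinate | O[C@@H]1[C@H](O)C[C@@](O[Si](CC)(CC)CC)(C(=O)OC(C)(C)C)C[C@H]1OCc1ccc(OC)cc1
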